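**Strategy.** The tetrahydrofuran ring of the bicycle (O, C9, C8, C8', C7'; lignan numbering) is opened at O–C7' and C8–C8'. This exposes O–C9–C8–C7 as the four-atom chain of butadiene monoxide and C7'–C8'–C9' as a catechol-derived arylidene malonate. A single palladium-catalysed, ligand-controlled [3+2] union of the racemic epoxide with the malonate forms both bonds, the ring and the C8 and C7' stereocentres. The vinyl group left on C8 is the future C7, and one of the twin esters is the future lactone carbonyl C9'. The pyrogallol ring then enters as an aryl ketone at C7, and substrate-controlled reduction with lactonisation closes the lactone ring.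

Key step: step 2

Numbering: C7, C8, C9 = carbinol carbon carrying the pyrogallol ring, adjacent ring-fusion carbon, ether CH2; C7', C8', C9' = carbinol carbon carrying the catechol ring, adjacent ring-fusion carbon, lactone carbonyl. The target is (7S,8R,7'S,8'S), cis-fused, with both aryl groups on the convex face (cis to H-8 and H-8').

Assumption: the (R,R)-ligand written in step 2 is taken to give the (4R)-cycloadduct; this sense cannot be read from simple allylic alkylations, and the (S,S)-ligand is used instead if the opposite sense is found.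

Design notes:
- C7 is set by hydride addition to an aryl ketone. For aryl-metal addition to the corresponding aldehyde, both the Felkin–Anh model and chelation through the ring oxygen predict the unwanted C7 epimer (aryl endo).
- Acid equilibration of the benzylic centres is not relied on, since exo and endo aryl groups in this ring system may differ little in energy.
- The pyrogallol unit comes from a 5-bromo-1,2,3-trioxygenated benzene, because bromination or metalation of pyrogallol ethers occurs at C4 and would give the 2,3,4-pattern.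

**Step 1**
Reactants: 1 3,4-bis(benzyloxy)benzaldehyde; 2 dimethyl malonate
Product: 3 dimethyl 2-[3,4-bis(benzyloxy)benzylidene]malonate
Conditions: piperidine (10 mol %), AcOH (10 mol %), toluene, reflux, Dean–Stark
Reagents that add atoms: none
Why: Knoevenagel condensation driven by azeotropic removal of water; the symmetrical malonate leaves no alkene geometry to control.

**Step 2**
Reactants: 3 dimethyl 2-[3,4-bis(benzyloxy)benzylidene]malonate; 4 butadiene monoxide (racemic, 1.5 equiv)
Product: 5 dimethyl (2R,4R)-2-[3,4-bis(benzyloxy)phenyl]-4-vinyltetrahydrofuran-3,3-dicarboxylate (aryl and vinyl trans)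
Conditions: Pd2(dba)3·CHCl3 (2.5 mol %), (R,R)-N,N'-(cyclohexane-1,2-diyl)bis[2-(diphenylphosphino)-1-naphthamide] (7.5 mol %), THF, rt, 4 added by syringe pump over 4 h
Reagents that add atoms: none
Why: Zerovalent palladium opens either enantiomer of 4 to an alkoxy π-allyl zwitterion, whose alkoxide adds reversibly to C7' of 3 (oxa-Michael) and whose internal allyl carbon is then attacked by the malonate carbanion so formed, releasing the catalyst. The closest known reaction type is the palladium-catalysed [3+2] cycloaddition of vinyl epoxides with doubly activated alkenes, run here as a dynamic kinetic asymmetric transformation. The tetrahydrofuran ring closes by 5-exo attack of C8' on the allyl unit (bond C8'–C8), the alternative 7-endo attack at the allyl terminus being far slower. C8 is controlled by the chiral ligand, because the diastereomeric allyl complexes interconvert by π–σ–π isomerisation faster than they cyclise when 4 is kept at low concentration; C7' is controlled relative to C8 in the same transition state, the aryl group and the ligand-bearing allyl fragment taking opposite faces of the forming ring, and the reversible oxa-Michael step lets the faster-closing diastereomer drain the equilibrium. The step needs branched regioselectivity, enantioselectivity at C8 and trans selectivity between C7' and C8, which are secured by the five-membered ring size, the ligand pocket and the reversibility of the first bond respectively.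

**Step 3**
Reactants: 5 dimethyl (2R,4R)-2-[3,4-bis(benzyloxy)phenyl]-4-vinyltetrahydrofuran-3,3-dicarboxylate
Product: 8 (3R,5R)-5-[3,4-bis(benzyloxy)phenyl]-4,4-bis(methoxycarbonyl)tetrahydrofuran-3-carboxylic acid, via ozonide 6 (not isolated), via aldehyde 7 (not isolated)
Conditions: O3, CH2Cl2, −78 °C (Sudan Red 7B end point); Me2S, −78 °C to rt; concentrate; NaClO2, NaH2PO4, 2-methyl-2-butene, t-BuOH/H2O, 0 °C to rt
Reagents that add atoms: ozone O=[O+][O-]; sodium chlorite [Na+].[O-]Cl=O
Why: Ozonolysis with reductive work-up cleaves only the terminal alkene (the dye end point spares the alkoxyarene), and Pinnick oxidation of the crude α-branched aldehyde under buffered, non-enolising conditions should give the acid with C8 untouched.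

**Step 4**
Reactants: 9 5-bromo-1,2,3-trimethoxybenzene
Product: 10 5-bromobenzene-1,2,3-triol
Conditions: BBr3 (3.5 equiv), CH2Cl2, −78 °C to rt; H2O
Reagents that add atoms: none
Why: Boron tribromide demethylation of aryl methyl ethers (Lewis acid-assisted SN2 at methyl) leaves the aryl bromide, which fixes the 3,4,5-substitution pattern, intact.

**Step 5**
Reactants: 10 5-bromobenzene-1,2,3-triol
Product: 11 5-bromo-1,2,3-tris(benzyloxy)benzene
Conditions: BnBr (3.6 equiv), K2CO3, DMF, 60 °C, under N2
Reagents that add atoms: benzyl bromide BrCc1ccccc1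
Why: Williamson etherification of the three phenols, run under nitrogen because the triol is air-sensitive.

**Step 6**
Reactants: 8 (3R,5R)-5-[3,4-bis(benzyloxy)phenyl]-4,4-bis(methoxycarbonyl)tetrahydrofuran-3-carboxylic acid; 11 5-bromo-1,2,3-tris(benzyloxy)benzene
Product: 15 dimethyl (2R,4R)-2-[3,4-bis(benzyloxy)phenyl]-4-[3,4,5-tris(benzyloxy)benzoyl]tetrahydrofuran-3,3-dicarboxylate, via acid chloride 12 (not isolated), via aryllithium 13 (not isolated), via arylzinc chloride 14 (not isolated)
Conditions: 8, (COCl)2, DMF (cat.), CH2Cl2, 0 °C to rt, evaporate; separately 11, n-BuLi, THF, −78 °C, then ZnCl2, −78 to 0 °C; combine, Pd(PPh3)4 (5 mol %), THF, 0 °C to rt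
Reagents that add atoms: none
Why: Negishi acylation, in which the acid chloride adds oxidatively to zerovalent palladium and couples with the arylzinc reagent, which tolerates the methyl esters and is too weakly basic to enolise the product ketone, so C8 should be kept.

**Step 7**
Reactants: 15 dimethyl (2R,4R)-2-[3,4-bis(benzyloxy)phenyl]-4-[3,4,5-tris(benzyloxy)benzoyl]tetrahydrofuran-3,3-dicarboxylate
Product: 17 methyl (1S,4S,5R,8R)-8-[3,4-bis(benzyloxy)phenyl]-2-oxo-4-[3,4,5-tris(benzyloxy)phenyl]-3,7-dioxabicyclo[3.3.0]octane-1-carboxylate, via lithium alkoxide 16 (not isolated)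
Conditions: Li[HB(s-Bu)3] (1.2 equiv), THF, −78 °C; warm to rt; H2O
Reagents that add atoms: none
Why: Felkin–Anh-controlled hydride reduction of the α-branched aryl ketone (attack anti to the quaternary C8' with H-8 next to the aryl group; chelation of lithium by the ring oxygen predicts the same face) should give the (7S)-alkoxide 16, which acylates itself on the cis ester (intramolecular transesterification, 5-exo-trig) to the cis-fused lactone with the pyrogallol ring exo.

**Step 8**
Reactants: 17 methyl (1S,4S,5R,8R)-8-[3,4-bis(benzyloxy)phenyl]-2-oxo-4-[3,4,5-tris(benzyloxy)phenyl]-3,7-dioxabicyclo[3.3.0]octane-1-carboxylate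
Product: 19 (1S,4S,5R,8S)-8-[3,4-bis(benzyloxy)phenyl]-4-[3,4,5-tris(benzyloxy)phenyl]-3,7-dioxabicyclo[3.3.0]octan-2-one, via lithium carboxylate 18 (not isolated)
Conditions: LiCl (3 equiv), H2O (2 equiv), DMSO, 120–130 °C
Reagents that add atoms: none
Why: Krapcho dealkoxycarbonylation, in which chloride removes the ester methyl group by SN2, the β-carbonyl carboxylate loses carbon dioxide and the lactone enolate is protonated at C8' to give the only possible, cis-fused ring junction (H-8' cis to H-8).

**Step 9**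
Reactants: 19 (1S,4S,5R,8S)-8-[3,4-bis(benzyloxy)phenyl]-4-[3,4,5-tris(benzyloxy)phenyl]-3,7-dioxabicyclo[3.3.0]octan-2-one
Product: 20 (1S,4S,5R,8S)-8-(3,4-dihydroxyphenyl)-4-(3,4,5-trihydroxyphenyl)-3,7-dioxabicyclo[3.3.0]octan-2-one (CNP0290035.1)
Conditions: H2 (1 atm), 10% Pd/C, EtOAc/THF 1:1, rt, stopped at the calculated uptake; filtered under argon
Reagents that add atoms: none
Why: Catalytic hydrogenolysis of the five aryl benzyl ethers, which under neutral, acid-free conditions in an aprotic solvent should cleave much faster than the ring benzylic C–O bonds of the lactone and the ether, and which releases the air-sensitive polyphenol without aqueous work-up.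

**Compound list**

1 | 3,4-bis(benzyloxy)benzaldehyde | O=Cc1ccc(OCc2ccccc2)c(OCc2ccccc2)c1 | starting material
2 | dimethyl malonate | COC(=O)CC(=O)OC | starting material
3 | dimethyl 2-[3,4-bis(benzyloxy)benzylidene]malonate | COC(=O)C(=Cc1ccc(OCc2ccccc2)c(OCc2ccccc2)c1)C(=O)OC | intermediate
4 | butadiene monoxide (2-vinyloxirane), racemic | C=CC1CO1 | starting material
5 | dimethyl (2R,4R)-2-[3,4-bis(benzyloxy)phenyl]-4-vinyltetrahydrofuran-3,3-dicarboxylate | C=C[C@H]1CO[C@H](c2ccc(OCc3ccccc3)c(OCc3ccccc3)c2)C1(C(=O)OC)C(=O)OC | intermediate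
6 | dimethyl (2R,4R)-2-[3,4-bis(benzyloxy)phenyl]-4-(1,2,4-trioxolan-3-yl)tetrahydrofuran-3,3-dicarboxylate (ozonide, both epimers at the trioxolane carbon) | C1OC(OO1)[C@H]1CO[C@H](c2ccc(OCc3ccccc3)c(OCc3ccccc3)c2)C1(C(=O)OC)C(=O)OC | intermediate (not isolated)
7 | dimethyl (2R,4R)-2-[3,4-bis(benzyloxy)phenyl]-4-formyltetrahydrofuran-3,3-dicarboxylate | O=C[C@H]1CO[C@H](c2ccc(OCc3ccccc3)c(OCc3ccccc3)c2)C1(C(=O)OC)C(=O)OC | intermediate (not isolated)
8 | (3R,5R)-5-[3,4-bis(benzyloxy)phenyl]-4,4-bis(methoxycarbonyl)tetrahydrofuran-3-carboxylic acid | OC(=O)[C@H]1CO[C@H](c2ccc(OCc3ccccc3)c(OCc3ccccc3)c2)C1(C(=O)OC)C(=O)OC | intermediate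
9 | 5-bromo-1,2,3-trimethoxybenzene | COc1cc(Br)cc(OC)c1OC | starting material
10 | 5-bromobenzene-1,2,3-triol | Oc1cc(Br)cc(O)c1O | intermediate
11 | 5-bromo-1,2,3-tris(benzyloxy)benzene | Brc1cc(OCc2ccccc2)c(OCc2ccccc2)c(OCc2ccccc2)c1 | intermediate
12 | dimethyl (2R,4R)-2-[3,4-bis(benzyloxy)phenyl]-4-(chlorocarbonyl)tetrahydrofuran-3,3-dicarboxylate | ClC(=O)[C@H]1CO[C@H](c2ccc(OCc3ccccc3)c(OCc3ccccc3)c2)C1(C(=O)OC)C(=O)OC | intermediate (not isolated)
13 | [3,4,5-tris(benzyloxy)phenyl]lithium | [Li]c1cc(OCc2ccccc2)c(OCc2ccccc2)c(OCc2ccccc2)c1 | intermediate (not isolated)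
14 | [3,4,5-tris(benzyloxy)phenyl]zinc chloride | Cl[Zn]c1cc(OCc2ccccc2)c(OCc2ccccc2)c(OCc2ccccc2)c1 | intermediate (not isolated)
15 | dimethyl (2R,4R)-2-[3,4-bis(benzyloxy)phenyl]-4-[3,4,5-tris(benzyloxy)benzoyl]tetrahydrofuran-3,3-dicarboxylate | O=C(c1cc(OCc2ccccc2)c(OCc2ccccc2)c(OCc2ccccc2)c1)[C@H]1CO[C@H](c2ccc(OCc3ccccc3)c(OCc3ccccc3)c2)C1(C(=O)OC)C(=O)OC | intermediate
16 | lithium alkoxide of dimethyl (2R,4R)-2-[3,4-bis(benzyloxy)phenyl]-4-{(S)-hydroxy[3,4,5-tris(benzyloxy)phenyl]methyl}tetrahydrofuran-3,3-dicarboxylate | [Li+].[O-][C@H](c1cc(OCc2ccccc2)c(OCc2ccccc2)c(OCc2ccccc2)c1)[C@H]1CO[C@H](c2ccc(OCc3ccccc3)c(OCc3ccccc3)c2)C1(C(=O)OC)C(=O)OC | intermediate (not isolated)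
17 | methyl (1S,4S,5R,8R)-8-[3,4-bis(benzyloxy)phenyl]-2-oxo-4-[3,4,5-tris(benzyloxy)phenyl]-3,7-dioxabicyclo[3.3.0]octane-1-carboxylate (cis-fused, both aryl groups exo) | O=C1O[C@H](c3cc(OCc4ccccc4)c(OCc4ccccc4)c(OCc4ccccc4)c3)[C@H]2CO[C@H](c3ccc(OCc4ccccc4)c(OCc4ccccc4)c3)[C@@]12C(=O)OC | intermediate
18 | lithium (1S,4S,5R,8R)-8-[3,4-bis(benzyloxy)phenyl]-2-oxo-4-[3,4,5-tris(benzyloxy)phenyl]-3,7-dioxabicyclo[3.3.0]octane-1-carboxylate | O=C1O[C@H](c3cc(OCc4ccccc4)c(OCc4ccccc4)c(OCc4ccccc4)c3)[C@H]2CO[C@H](c3ccc(OCc4ccccc4)c(OCc4ccccc4)c3)[C@@]12C(=O)[O-].[Li+] | intermediate (not isolated)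
19 | (1S,4S,5R,8S)-8-[3,4-bis(benzyloxy)phenyl]-4-[3,4,5-tris(benzyloxy)phenyl]-3,7-dioxabicyclo[3.3.0]octan-2-one | O=C1O[C@H](c3cc(OCc4ccccc4)c(OCc4ccccc4)c(OCc4ccccc4)c3)[C@H]2CO[C@H](c3ccc(OCc4ccccc4)c(OCc4ccccc4)c3)[C@@H]12 | intermediate
20 | (1S,4S,5R,8S)-8-(3,4-dihydroxyphenyl)-4-(3,4,5-trihydroxyphenyl)-3,7-dioxabicyclo[3.3.0]octan-2-one | O=C1O[C@H](c2cc(O)c(O)c(O)c2)[C@H]2CO[C@H](c3ccc(O)c(O)c3)[C@@H]12 | target

**Step count and risks**

Total step count: 9. Longest linear sequence: 7 (steps 1, 2, 3, 6, 7, 8, 9); steps 4 and 5 form the side branch that joins at step 6.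

Steps most likely to fail:

Step 2. Capture of the alkoxide zwitterion by the electron-rich, only moderately electrophilic arylidene malonate may be slow, so that the epoxide is lost to isomerisation and oligomerisation. Ring closure may also outrun equilibration of the allyl complexes and erode the enantiomeric and trans selectivity. The fallback changes the acceptor class and sets out from 1 and 4. Condensation of 1 with Meldrum's acid (EtOH, rt, no catalyst) gives 5-[3,4-bis(benzyloxy)benzylidene]-2,2-dimethyl-1,3-dioxane-4,6-dione F1. This is a far stronger Michael acceptor, and its more stabilised carbanion closes the ring more slowly, which leaves time for allyl equilibration. The same palladium-catalysed cycloaddition with 4 then gives (1R,4R)-1-[3,4-bis(benzyloxy)phenyl]-8,8-dimethyl-4-vinyl-2,7,9-trioxaspiro[4.5]decane-6,10-dione F2. NaOMe in MeOH opens the dioxanedione with loss of acetone to (2R,4R)-2-[3,4-bis(benzyloxy)phenyl]-3-(methoxycarbonyl)-4-vinyltetrahydrofuran-3-carboxylic acid F3 (both epimers at C3). Esterification with TMSCHN2 returns the route at 5.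

Step 8. At 120–130 °C the lactone is a malonate-type leaving group on a benzylic carbon that carries an electron-rich arene. Chloride- or solvent-assisted opening at C7 followed by reclosure would epimerise C7 or end in elimination. The fallback sets out from 17 and separates ester cleavage from decarboxylation. Me3SnOH (1,2-dichloroethane, 70 °C) hydrolyses the methyl ester by attack at the acyl carbon; any lactone that opens recloses with retention on acidification. This gives (1S,4S,5R,8R)-8-[3,4-bis(benzyloxy)phenyl]-2-oxo-4-[3,4,5-tris(benzyloxy)phenyl]-3,7-dioxabicyclo[3.3.0]octane-1-carboxylic acid F4. The free acid is then decarboxylated thermally through the cyclic six-membered transition state in toluene at 90 °C, which returns the route at 19.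

Step 7. Poor facial selectivity in the hydride addition would give the C7-epimeric alkoxide, which lactonises just as readily. The fallback sets out from 15 and inverts the wrong epimer instead of trying to avoid it. The co-formed methyl (1S,4R,5R,8R)-8-[3,4-bis(benzyloxy)phenyl]-2-oxo-4-[3,4,5-tris(benzyloxy)phenyl]-3,7-dioxabicyclo[3.3.0]octane-1-carboxylate F5 (pyrogallol ring endo) is separated. LiOH (1.1 equiv, THF/H2O, 0 °C) opens it to (2R,3R,4R)-2-[3,4-bis(benzyloxy)phenyl]-4-{(R)-hydroxy[3,4,5-tris(benzyloxy)phenyl]methyl}-3-(methoxycarbonyl)tetrahydrofuran-3-carboxylic acid F6. Mitsunobu lactonisation (PPh3, DIAD, THF, 0 °C) recloses the ring with inversion at C7 and returns the route at 17.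

**Further compounds**

F1 | step 2 | 5-[3,4-bis(benzyloxy)benzylidene]-2,2-dimethyl-1,3-dioxane-4,6-dione | CC1(C)OC(=O)C(=Cc2ccc(OCc3ccccc3)c(OCc3ccccc3)c2)C(=O)O1
F2 | step 2 | (1R,4R)-1-[3,4-bis(benzyloxy)phenyl]-8,8-dimethyl-4-vinyl-2,7,9-trioxaspiro[4.5]decane-6,10-dione | C=C[C@H]1CO[C@H](c2ccc(OCc3ccccc3)c(OCc3ccccc3)c2)C12C(=O)OC(C)(C)OC2=O
F3 | step 2 | (2R,4R)-2-[3,4-bis(benzyloxy)phenyl]-3-(methoxycarbonyl)-4-vinyltetrahydrofuran-3-carboxylic acid (both epimers at C3) | C=C[C@H]1CO[C@H](c2ccc(OCc3ccccc3)c(OCc3ccccc3)c2)C1(C(=O)O)C(=O)OC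
F4 | step 8 | (1S,4S,5R,8R)-8-[3,4-bis(benzyloxy)phenyl]-2-oxo-4-[3,4,5-tris(benzyloxy)phenyl]-3,7-dioxabicyclo[3.3.0]octane-1-carboxylic acid | O=C1O[C@H](c3cc(OCc4ccccc4)c(OCc4ccccc4)c(OCc4ccccc4)c3)[C@H]2CO[C@H](c3ccc(OCc4ccccc4)c(OCc4ccccc4)c3)[C@@]12C(=O)O
F5 | step 7 | methyl (1S,4R,5R,8R)-8-[3,4-bis(benzyloxy)phenyl]-2-oxo-4-[3,4,5-tris(benzyloxy)phenyl]-3,7-dioxabicyclo[3.3.0]octane-1-carboxylate | O=C1O[C@@H](c3cc(OCc4ccccc4)c(OCc4ccccc4)c(OCc4ccccc4)c3)[C@H]2CO[C@H](c3ccc(OCc4ccccc4)c(OCc4ccccc4)c3)[C@@]12C(=O)OC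
F6 | step 7 | (2R,3R,4R)-2-[3,4-bis(benzyloxy)phenyl]-4-{(R)-hydroxy[3,4,5-tris(benzyloxy)phenyl]methyl}-3-(methoxycarbonyl)tetrahydrofuran-3-carboxylic acid | O[C@@H](c1cc(OCc2ccccc2)c(OCc2ccccc2)c(OCc2ccccc2)c1)[C@H]1CO[C@H](c2ccc(OCc3ccccc3)c(OCc3ccccc3)c2)[C@]1(C(=O)O)C(=O)OC
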